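**Retrosynthetic overview**
- The target comes from desilylation of its phenol TBS ether; the ten-membered carbocycle (the only ring made, and made last) is closed by ring-closing metathesis at the C7=C8 alkene of an acyclic triene that already holds the Z C1=C2 alkene and all three stereocentres.
- The triene comes from an Evans–Tishchenko reduction of a β-hydroxy enone with 4-(silyloxy)benzaldehyde, which sets C3 (anti to C5) and places the aroyl group on O5 in one operation.
- The enone comes from a Weinreb amide (C3–C7 fragment) and a Z-alkenyllithium (C8–C10, C1, C2 fragment).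
- The amide comes from an Evans syn-aldol of an N-isovaleryl oxazolidinone with 3-methylbut-3-enal (sets C4 and C5); the Z-iodide comes from propargyl alcohol by anti-carbomagnesiation/iodination, bromination and allyl Grignard coupling.

Assumption: the SMILES is taken at face value, i.e. (3R,4R,5R) with both ring alkenes Z; atom labels follow the ring in SMILES order (C1 = first methyl-bearing ring carbon, C2 = CH, C3 = CHOH, C4 = CH-iPr, C5 = CH-O-aroyl, C6 = CH2, C7 = C-Me, C8 = CH, C9 and C10 = CH2).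

**Route**

Step 1
Reactants: 1 3-methylbut-3-en-1-ol
Product: 2 3-methylbut-3-enal
Conditions: Dess–Martin periodinane (1.2 equiv), CH2Cl2, 0 °C to rt, 1 h; dilute with pentane, filter, use the cold solution at once
Reagents that add atoms: none
Why: Dess–Martin oxidation takes the primary homoallylic alcohol to the aldehyde under non-enolising conditions, so the β,γ-alkene does not move into conjugation before the aldehyde is used.

Step 2
Reactants: 3 (4S)-4-benzyl-1,3-oxazolidin-2-one; 4 3-methylbutanoyl chloride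
Product: 6 (4S)-4-benzyl-3-(3-methylbutanoyl)-1,3-oxazolidin-2-one, via lithium oxazolidinide 5 (not isolated)
Conditions: n-BuLi (1.05 equiv), THF, −78 °C; then 4, −78 to 0 °C
Reagents that add atoms: none
Why: N-acylation of the lithiated Evans auxiliary by the acid chloride is fast and clean and installs the (S)-benzyl controller for C4 and C5.

Step 3
Reactants: 6 (4S)-4-benzyl-3-(3-methylbutanoyl)-1,3-oxazolidin-2-one; 2 3-methylbut-3-enal
Product: 9 (4S)-4-benzyl-3-[(2S,3R)-3-hydroxy-5-methyl-2-(propan-2-yl)hex-5-enoyl]-1,3-oxazolidin-2-one, via Z-dibutylboron enolate 7 (not isolated), via dibutylboron aldolate 8 (not isolated)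
Conditions: Bu2BOTf (1.2 equiv), i-Pr2NEt (1.4 equiv), CH2Cl2, 0 °C; 2 (2 equiv), −78 to 0 °C; pH 7 buffer, MeOH, 30% H2O2, 0 °C
Reagents that add atoms: none
Why: In this Evans syn-aldol reaction the Z-boron enolate reacts through a closed Zimmerman–Traxler chair on the face away from the benzyl group, giving the (2S,3R) syn adduct, which is the C4 (isopropyl)/C5 (oxygen) syn pair of the target in the correct absolute sense.

Step 4
Reactants: 9 (4S)-4-benzyl-3-[(2S,3R)-3-hydroxy-5-methyl-2-(propan-2-yl)hex-5-enoyl]-1,3-oxazolidin-2-one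
Product: 10 (2S,3R)-3-hydroxy-N-methoxy-N,5-dimethyl-2-(propan-2-yl)hex-5-enamide
Conditions: MeNHOMe·HCl (3 equiv), AlMe3 (3 equiv), CH2Cl2, −10 °C to rt; cold dilute aq. HCl work-up
Reagents that add atoms: N,O-dimethylhydroxylamine hydrochloride, CNOC.Cl
Why: Weinreb transamidation by the aluminium amide is directed to the exocyclic carbonyl by the aluminium alkoxide of the free β-hydroxyl, so the hindered imide is cleaved without touching either stereocentre and the auxiliary is recovered.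

Step 5
Reactants: 11 prop-2-yn-1-ol
Product: 13 (2Z)-3-iodo-2-methylprop-2-en-1-ol, via cyclic alkenylmagnesium alkoxide 12 (not isolated)
Conditions: MeMgBr (2.5 equiv), CuI (10 mol%), THF, −10 °C to rt; then I2 (1.2 equiv), −10 °C to rt; aq. NH4Cl
Reagents that add atoms: methylmagnesium bromide, C[Mg]Br; iodine, II
Why: Copper-catalysed anti-carbomagnesiation of the propargylic alkoxide places methyl on C2 and magnesium on C3 within a five-membered chelate, and iodinolysis with retention gives only the Z-iodide (iodine cis to CH2OH).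

Step 6
Reactants: 13 (2Z)-3-iodo-2-methylprop-2-en-1-ol
Product: 14 (1Z)-3-bromo-1-iodo-2-methylprop-1-ene
Conditions: PBr3 (0.4 equiv), Et2O, 0 °C
Reagents that add atoms: phosphorus tribromide, BrP(Br)Br
Why: SN2 bromination of the primary allylic alcohol leaves the vinyl iodide and the alkene geometry untouched.

Step 7
Reactants: 14 (1Z)-3-bromo-1-iodo-2-methylprop-1-ene; 15 allylmagnesium bromide
Product: 16 (1Z)-1-iodo-2-methylhexa-1,5-diene
Conditions: 15 (1.2 equiv), THF, −40 to 0 °C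
Reagents that add atoms: none
Why: In this allyl–allyl coupling the allyl Grignard displaces the primary allylic bromide (SN2) far faster than it can exchange with the vinyl iodide, giving the 1,5-diene with the Z-iodoalkene intact.

Step 8
Reactants: 10 (2S,3R)-3-hydroxy-N-methoxy-N,5-dimethyl-2-(propan-2-yl)hex-5-enamide; 16 (1Z)-1-iodo-2-methylhexa-1,5-diene
Product: 20 (4R,5S,7Z)-4-hydroxy-2,8-dimethyl-5-(propan-2-yl)dodeca-1,7,11-trien-6-one, via Z-alkenyllithium 17 (not isolated), via chloromagnesium alkoxide 18 (not isolated), via tetrahedral lithium adduct 19 (not isolated)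
Conditions: 16 (1.5 equiv), t-BuLi (3.0 equiv), Et2O, −78 °C; cannulate into 10 pre-treated with i-PrMgCl (1.05 equiv), THF, −78 to −20 °C; aq. NH4Cl
Reagents that add atoms: none
Why: Iodine–lithium exchange with retention gives the configurationally stable Z-alkenyllithium, which adds once to the amide (Weinreb ketone synthesis, hydroxyl masked in situ as its magnesium alkoxide), and the chelated tetrahedral adduct collapses to the Z-enone only on quench, so there is no over-addition.

Step 9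
Reactants: 21 4-hydroxybenzaldehyde
Product: 22 4-[(tert-butyldimethylsilyl)oxy]benzaldehyde
Conditions: TBSCl (1.1 equiv), imidazole (1.1 equiv), DMF, rt
Reagents that add atoms: tert-butyldimethylsilyl chloride, CC(C)(C)[Si](C)(C)Cl
Why: Silylation of the phenol removes the acidic proton that would quench the samarium catalyst in the next step.

Step 10
Reactants: 20 (4R,5S,7Z)-4-hydroxy-2,8-dimethyl-5-(propan-2-yl)dodeca-1,7,11-trien-6-one; 22 4-[(tert-butyldimethylsilyl)oxy]benzaldehyde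
Product: 24 (4R,5R,6R,7Z)-6-hydroxy-2,8-dimethyl-5-(propan-2-yl)dodeca-1,7,11-trien-4-yl 4-[(tert-butyldimethylsilyl)oxy]benzoate, via samarium-bound hemiacetal 23 (not isolated)
Conditions: SmI2 (0.3 equiv), 22 (5 equiv), THF, −10 °C, dark
Reagents that add atoms: none
Why: In this Evans–Tishchenko reduction the hemiacetal formed on the C5 hydroxyl delivers its hydride intramolecularly to the C3 ketone through a chair-like samarium-bridged transition state, which sets C3-OH anti to C5-O (3R) and leaves the aroyl group on O5 only.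

Step 11
Reactants: 24 (4R,5R,6R,7Z)-6-hydroxy-2,8-dimethyl-5-(propan-2-yl)dodeca-1,7,11-trien-4-yl 4-[(tert-butyldimethylsilyl)oxy]benzoate
Product: 25 (1R,3Z,7Z,9R,10R)-9-hydroxy-3,7-dimethyl-10-(propan-2-yl)cyclodeca-3,7-dien-1-yl 4-[(tert-butyldimethylsilyl)oxy]benzoate
Conditions: second-generation Hoveyda–Grubbs catalyst RuCl2(H2IMes)(=CH-C6H4-2-O-i-Pr) (15 mol%, in portions), 1,4-benzoquinone (20 mol%), toluene (1 mM), 80 °C, argon sparge
Reagents that add atoms: none
Why: Ring-closing metathesis starts at the terminal vinyl group and closes onto the 1,1-disubstituted alkene with loss of ethene at high dilution, the existing Z C1=C2 alkene bringing the chain ends together and ring strain favouring the Z geometry at the new trisubstituted C7=C8 alkene (to be confirmed by NOE).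

Step 12
Reactants: 25 (1R,3Z,7Z,9R,10R)-9-hydroxy-3,7-dimethyl-10-(propan-2-yl)cyclodeca-3,7-dien-1-yl 4-[(tert-butyldimethylsilyl)oxy]benzoate
Product: 26 (1R,3Z,7Z,9R,10R)-9-hydroxy-3,7-dimethyl-10-(propan-2-yl)cyclodeca-3,7-dien-1-yl 4-hydroxybenzoate
Conditions: TBAF (1.1 equiv), AcOH (1.2 equiv), THF, 0 °C
Reagents that add atoms: none
Why: Buffered fluoride desilylation cleaves the labile aryl silyl ether while the acetic acid keeps the medium from cleaving the ester or moving it to the free C3 hydroxyl.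

**Compound list**

1 | 3-methylbut-3-en-1-ol | C=C(C)CCO | starting material
2 | 3-methylbut-3-enal | C=C(C)CC=O | intermediate
3 | (4S)-4-benzyl-1,3-oxazolidin-2-one | O=C1N[C@@H](Cc2ccccc2)CO1 | starting material
4 | 3-methylbutanoyl chloride | CC(C)CC(=O)Cl | starting material
5 | lithium (4S)-4-benzyl-2-oxo-1,3-oxazolidin-3-ide | [Li]N1C(=O)OC[C@@H]1Cc1ccccc1 | intermediate (not isolated)
6 | (4S)-4-benzyl-3-(3-methylbutanoyl)-1,3-oxazolidin-2-one | CC(C)CC(=O)N1C(=O)OC[C@@H]1Cc1ccccc1 | intermediate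
7 | (4S)-4-benzyl-3-[(1Z)-1-[(dibutylboranyl)oxy]-3-methylbut-1-en-1-yl]-1,3-oxazolidin-2-one (Z-boron enolate) | CC(C)/C=C(\OB(CCCC)CCCC)N1C(=O)OC[C@@H]1Cc1ccccc1 | intermediate (not isolated)
8 | (4S)-4-benzyl-3-[(2S,3R)-3-[(dibutylboranyl)oxy]-5-methyl-2-(propan-2-yl)hex-5-enoyl]-1,3-oxazolidin-2-one (boron aldolate) | O=C(N1C(=O)OC[C@@H]1Cc1ccccc1)[C@@H](C(C)C)[C@H](OB(CCCC)CCCC)CC(C)=C | intermediate (not isolated)
9 | (4S)-4-benzyl-3-[(2S,3R)-3-hydroxy-5-methyl-2-(propan-2-yl)hex-5-enoyl]-1,3-oxazolidin-2-one | O=C(N1C(=O)OC[C@@H]1Cc1ccccc1)[C@@H](C(C)C)[C@H](O)CC(C)=C | intermediate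
10 | (2S,3R)-3-hydroxy-N-methoxy-N,5-dimethyl-2-(propan-2-yl)hex-5-enamide | CON(C)C(=O)[C@@H](C(C)C)[C@H](O)CC(C)=C | intermediate
11 | prop-2-yn-1-ol | C#CCO | starting material
12 | 4-methyl-2,5-dihydro-1,2-oxamagnesole (cyclic Z-alkenylmagnesium alkoxide) | CC1=C[Mg]OC1 | intermediate (not isolated)
13 | (2Z)-3-iodo-2-methylprop-2-en-1-ol | OC/C(C)=C\I | intermediate
14 | (1Z)-3-bromo-1-iodo-2-methylprop-1-ene | BrC/C(C)=C\I | intermediate
15 | allylmagnesium bromide | C=CC[Mg]Br | starting material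
16 | (1Z)-1-iodo-2-methylhexa-1,5-diene | C=CCC/C(C)=C\I | intermediate
17 | [(1Z)-2-methylhexa-1,5-dien-1-yl]lithium | C=CCC/C(C)=C\[Li] | intermediate (not isolated)
18 | chloromagnesium alkoxide of amide 10 | CON(C)C(=O)[C@@H](C(C)C)[C@H](O[Mg]Cl)CC(C)=C | intermediate (not isolated)
19 | tetrahedral adduct of 17 and 18 (lithium N-methoxy-N-methyl hemiaminal alkoxide, C5-O-MgCl) | CON(C)C(O[Li])(/C=C(/C)CCC=C)[C@@H](C(C)C)[C@H](O[Mg]Cl)CC(C)=C | intermediate (not isolated)
20 | (4R,5S,7Z)-4-hydroxy-2,8-dimethyl-5-(propan-2-yl)dodeca-1,7,11-trien-6-one | C=CCC/C(C)=C\C(=O)[C@@H](C(C)C)[C@H](O)CC(C)=C | intermediate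
21 | 4-hydroxybenzaldehyde | O=Cc1ccc(O)cc1 | starting material
22 | 4-[(tert-butyldimethylsilyl)oxy]benzaldehyde | CC(C)(C)[Si](C)(C)Oc1ccc(C=O)cc1 | intermediate
23 | hemiacetal of 22 on the C5 hydroxyl of 20, held on samarium (drawn as the free hemiacetal) | C=CCC/C(C)=C\C(=O)[C@@H](C(C)C)[C@H](OC(O)c1ccc(O[Si](C)(C)C(C)(C)C)cc1)CC(C)=C | intermediate (not isolated)
24 | (4R,5R,6R,7Z)-6-hydroxy-2,8-dimethyl-5-(propan-2-yl)dodeca-1,7,11-trien-4-yl 4-[(tert-butyldimethylsilyl)oxy]benzoate | C=CCC/C(C)=C\[C@@H](O)[C@@H](C(C)C)[C@H](OC(=O)c1ccc(O[Si](C)(C)C(C)(C)C)cc1)CC(C)=C | intermediate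
25 | (1R,3Z,7Z,9R,10R)-9-hydroxy-3,7-dimethyl-10-(propan-2-yl)cyclodeca-3,7-dien-1-yl 4-[(tert-butyldimethylsilyl)oxy]benzoate | C/C1=C/[C@@H](O)[C@@H](C(C)C)[C@H](OC(=O)c2ccc(O[Si](C)(C)C(C)(C)C)cc2)C/C(C)=C\CC1 | intermediate
26 | (1R,3Z,7Z,9R,10R)-9-hydroxy-3,7-dimethyl-10-(propan-2-yl)cyclodeca-3,7-dien-1-yl 4-hydroxybenzoate | C/C1=C/[C@@H](O)[C@@H](C(C)C)[C@H](OC(=O)c2ccc(O)cc2)C/C(C)=C\CC1 | target

**Counts and risks**

Total step count: 12. Longest linear sequence: 7 steps (steps 1, 3, 4, 8, 10, 11, 12; the branch through steps 5, 6, 7 is equally long). Steps 2 and 9 are side branches.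

Steps most likely to fail:

Step 11 (ring-closing metathesis to a ten-membered ring with a trisubstituted alkene). The triene may oligomerise or give the E ring alkene. The fallback closes the ring one stage earlier, at the ketone oxidation level. It sets out from 20: the same ruthenium catalyst at 1 mM gives (2Z,6Z,9R,10S)-9-hydroxy-3,7-dimethyl-10-(propan-2-yl)cyclodeca-2,6-dien-1-one F1, in which the sp2 C3 and the internal hydrogen bond of the β-hydroxy ketone fold the chain differently and there is no free allylic alcohol. The Evans–Tishchenko reduction with 22 and SmI2 is then run on the ring, and the route is rejoined at 25.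

Step 10 (Evans–Tishchenko reduction with an electron-rich aryl aldehyde). Hemiacetal formation and hydride transfer from 22 may be too slow. The fallback brings the aroyl group in by ordinary esterification and sets out from 20:
- Tishchenko reduction with acetaldehyde (SmI2 cat., THF, −10 °C) gives (4R,5R,6R,7Z)-6-hydroxy-2,8-dimethyl-5-(propan-2-yl)dodeca-1,7,11-trien-4-yl acetate F2, with C3 and the O3/O5 differentiation already fixed.
- TESOTf and 2,6-lutidine give (4R,5S,6R,7Z)-2,8-dimethyl-5-(propan-2-yl)-6-[(triethylsilyl)oxy]dodeca-1,7,11-trien-4-yl acetate F3.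
- i-Bu2AlH at −78 °C removes the acetate to give (4R,5S,6R,7Z)-2,8-dimethyl-5-(propan-2-yl)-6-[(triethylsilyl)oxy]dodeca-1,7,11-trien-4-ol F4.
- Separately, 22 is oxidised (NaClO2, NaH2PO4, 2-methylbut-2-ene) to 4-[(tert-butyldimethylsilyl)oxy]benzoic acid F5.
- EDC·HCl and DMAP join F4 and F5 to give (4R,5S,6R,7Z)-2,8-dimethyl-5-(propan-2-yl)-6-[(triethylsilyl)oxy]dodeca-1,7,11-trien-4-yl 4-[(tert-butyldimethylsilyl)oxy]benzoate F6.
- PPTS in MeOH at 0 °C removes only the alkyl triethylsilyl ether, and the route is rejoined at 24.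

Step 8 (alkenyllithium addition to a hindered, unprotected β-hydroxy Weinreb amide). Enolisation, retro-aldol or Z to E drift of the enone could erode the yield. The fallback makes the C2–C3 bond by a chromium-mediated coupling under non-basic conditions and sets out from 10:
- TESOTf and 2,6-lutidine give (2S,3R)-N-methoxy-N,5-dimethyl-2-(propan-2-yl)-3-[(triethylsilyl)oxy]hex-5-enamide F7.
- i-Bu2AlH in THF at −78 °C gives (2S,3R)-5-methyl-2-(propan-2-yl)-3-[(triethylsilyl)oxy]hex-5-enal F8.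
- Nozaki–Hiyama–Kishi coupling of F8 with iodide 16 (CrCl2 4 equiv, NiCl2 2 mol%, DMSO, rt) gives (4R,5R,7Z)-2,8-dimethyl-5-(propan-2-yl)-4-[(triethylsilyl)oxy]dodeca-1,7,11-trien-6-ol F9 as a mixture of C3 epimers, which does not matter.
- Dess–Martin oxidation gives (4R,5S,7Z)-2,8-dimethyl-5-(propan-2-yl)-4-[(triethylsilyl)oxy]dodeca-1,7,11-trien-6-one F10.
- HF·pyridine in THF at 0 °C removes the silyl group, and the route is rejoined at 20.

Further compounds
F1 | step 11 | (2Z,6Z,9R,10S)-9-hydroxy-3,7-dimethyl-10-(propan-2-yl)cyclodeca-2,6-dien-1-one | C/C1=C/C(=O)[C@@H](C(C)C)[C@H](O)C/C(C)=C\CC1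
F2 | step 10 | (4R,5R,6R,7Z)-6-hydroxy-2,8-dimethyl-5-(propan-2-yl)dodeca-1,7,11-trien-4-yl acetate | C=CCC/C(C)=C\[C@@H](O)[C@@H](C(C)C)[C@H](OC(C)=O)CC(C)=C
F3 | step 10 | (4R,5S,6R,7Z)-2,8-dimethyl-5-(propan-2-yl)-6-[(triethylsilyl)oxy]dodeca-1,7,11-trien-4-yl acetate | C=CCC/C(C)=C\[C@@H](O[Si](CC)(CC)CC)[C@@H](C(C)C)[C@H](OC(C)=O)CC(C)=C
F4 | step 10 | (4R,5S,6R,7Z)-2,8-dimethyl-5-(propan-2-yl)-6-[(triethylsilyl)oxy]dodeca-1,7,11-trien-4-ol | C=CCC/C(C)=C\[C@@H](O[Si](CC)(CC)CC)[C@@H](C(C)C)[C@H](O)CC(C)=C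
F5 | step 10 | 4-[(tert-butyldimethylsilyl)oxy]benzoic acid | CC(C)(C)[Si](C)(C)Oc1ccc(C(=O)O)cc1
F6 | step 10 | (4R,5S,6R,7Z)-2,8-dimethyl-5-(propan-2-yl)-6-[(triethylsilyl)oxy]dodeca-1,7,11-trien-4-yl 4-[(tert-butyldimethylsilyl)oxy]benzoate | C=CCC/C(C)=C\[C@@H](O[Si](CC)(CC)CC)[C@@H](C(C)C)[C@H](OC(=O)c1ccc(O[Si](C)(C)C(C)(C)C)cc1)CC(C)=C
F7 | step 8 | (2S,3R)-N-methoxy-N,5-dimethyl-2-(propan-2-yl)-3-[(triethylsilyl)oxy]hex-5-enamide | CON(C)C(=O)[C@@H](C(C)C)[C@H](O[Si](CC)(CC)CC)CC(C)=C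
F8 | step 8 | (2S,3R)-5-methyl-2-(propan-2-yl)-3-[(triethylsilyl)oxy]hex-5-enal | O=C[C@@H](C(C)C)[C@H](O[Si](CC)(CC)CC)CC(C)=C
F9 | step 8 | (4R,5R,7Z)-2,8-dimethyl-5-(propan-2-yl)-4-[(triethylsilyl)oxy]dodeca-1,7,11-trien-6-ol (C6 epimers) | C=CCC/C(C)=C\C(O)[C@@H](C(C)C)[C@H](O[Si](CC)(CC)CC)CC(C)=C
F10 | step 8 | (4R,5S,7Z)-2,8-dimethyl-5-(propan-2-yl)-4-[(triethylsilyl)oxy]dodeca-1,7,11-trien-6-one | C=CCC/C(C)=C\C(=O)[C@@H](C(C)C)[C@H](O[Si](CC)(CC)CC)CC(C)=C
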